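## Structural features

The target (37) is a cis-fused octahydronaphthalene. Ring A (C1 to C4a plus C8a) holds a cross-conjugated dienone: the C3=C4 alkene with a methyl on C3, and an exocyclic E alkene at C2 whose outer carbon carries a hydroxymethyl ketone. C1 sits between this dienone and a (2E,4Z,6E)-4,6-dimethylhepta-2,4,6-trienoic acid attached through C1′, so C1–H is doubly allylic and vinylogously acidic toward both carbonyl systems. Ring B (C4a to C8a) carries the contiguous C6-methyl, C7-hydroxyl, C8-methyl triad, all equatorial, next to the fusion carbons. The stereocentres C1, C8a, C8, C7 and C6 form an unbroken chain, and C4a is attached to C8a. The fragile points are the C1 stereocentre (epimerisation, or migration of a flanking alkene into conjugation), the Z trisubstituted C3′=C4′ alkene, the α-ketol and the free acid; together they exclude strong base and strong acid late in the route. The real difficulty is twofold: setting C4a, C8a, C8, C7 and C6 in the right relative and absolute sense, and attaching the C1 chain and the C2 enone without moving double bonds. The key step uses the fact that C8 carries a methyl and a hydrogen next to C8a: this is what remains when a C8 vinyl group takes up a hydrogen atom and the C8 radical adds to C8a, the β-carbon of a ring A enone whose carbonyl is the future C2.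

## Logic of the disconnections

37 from 36: only the two O–Si bonds are cut. The silyl ethers are kept to the end so that the last operation is a buffered fluoride treatment. The demand is that no base is used once the trienoic acid and the dienone flank C1.

36 from 30 and 34: the sp2–sp2 bond C4′–C5′ is cut. This keeps the carboxylic acid and the third alkene out of all earlier chemistry and makes the end convergent. The forward coupling must keep the Z geometry of a hindered alkenyl iodide and must run without base.

30 from 29: the exocyclic enone is traced to a tertiary C2 propargylic alcohol by a 1,3-shift of oxygen (C2–O cut, C=O formed on the far alkyne carbon). The alkylidene carbon, the ketone and the hydroxymethyl arm then all come from one alkyne. The rearrangement must be alkyne-selective on a carbinol that is also allylic, and must deliver the E isomer.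

29 from 27 and 28: the C3′=C4′ bond is cut. The Z geometry is stored in a configurationally stable alkenyl iodide, made while C2 is still a carbinol and C1–H is least acidic. The olefination must be Z-selective and must tolerate a free tertiary hydroxyl.

27 from 24 and 25: the C2–alkyne bond is cut and the enal is masked as its acetal. This returns to a simple ketone. The addition must occur at a hindered, easily enolised carbonyl without removing the C1 proton.

24 from 18 and 22: the C1–C1′ bond is cut. C1 is the only enolisable α-position of 18, so regiochemistry is not in question. The coupling must keep the E geometry of 22, must not move the new alkene into conjugation, and must leave the alkenyl group anti to C8.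

22 from 21 from 19: the acetal C–O bonds and the C–Br bond are cut, which leads to a commodity enal. The only demand is E geometry of the bromoalkene.

18 from 16: the C3=C4 π bond is removed. The saturated ketone is the direct product of ring B closure, and its C3 methyl makes enolisation toward C3 the thermodynamic one. The dehydrogenation must be regioselective for C3–C4 over C1–C8a.

16 from 15 (key): the C8–C8a bond is cut and ring B is opened. Two stereocentres (C8, C8a) and one ring disappear, leaving a monocyclic enone whose chain already holds C6 and C7. The forward step needs hydrogen-atom transfer to the vinyl group in the presence of the enone and a chair transition state that fixes both new centres. A check of the descriptors shows that 15 and 16 carry the configuration of 37 at every ring B and fusion centre they share. The design of 15 keeps the silyl ether (equatorial in the closing chair) and installs the C3 methyl before the cyclisation so that the later dehydrogenation is regiodefined.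

15 from 13: the C3–CH3 bond is cut. This gives the product of a standard annulation. The methylation must be kinetic (α′, not γ); its stereochemical outcome does not matter.

13 from 10 and 11: C4–C4a and C1=C8a are cut. Ring A then comes from a linear aldehyde, and C4a is set by a catalyst and not by the remote C6 and C7 centres. The enamine catalysis must tolerate the branched chain, and the aldol condensation must not epimerise C4a.

10 from 7 and 8: C4a–C5 is cut. This is a two-carbon aldehyde homologation of a primary iodide. The demand is substitution without elimination at a β-branched iodide.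

7 from 6, 5 and 4, and 4 from 1 and 2: after functional-group changes at C5, the C6–C7 bond is cut. An auxiliary-controlled syn-aldol sets both centres at once. It is preferred to adding a vinyl metal to a chiral α-methyl aldehyde, whose Felkin–Anh bias is modest. The demand is the (R) auxiliary.

34 from 31 and 32: the C–Sn and O–Sn bonds are cut. The reagent carries the acid as a stannyl ester, so no separate ester cleavage is needed later.

## Other disconnections considered

Alternative 1: The cut is C4a–C5, with C3–C7 present as a bond in the substrate. In the forward step a potassium alkoxide at C7 bearing a vinyl group undergoes an anionic oxy-Cope [3,3] shift that opens a bicyclo[2.2.2]octene to the cis-decalin, and the C6 enolate is methylated in the same flask to give A1.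
- In favour: the shift is stereospecific and the cis fusion follows from the bicyclic template. It is at least the equal of the chosen radical closure in mechanistic certainty.
- Better than the chosen plan on one point: C6 and C8 both flank the C7 ketone, so either methyl can be corrected by equilibration, whereas step 8 fixes C8 irreversibly.
- Also better: the C3=C4 alkene arrives in place, so no dehydrogenation is needed.
- Against: the absolute configuration must come from an asymmetric dearomatisation or cycloaddition, which is harder to secure than an auxiliary aldol plus an amine catalyst.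
- Against: the C7 ketone must be reduced to the equatorial alcohol between two methyl-bearing carbons.
- Against: the dihydrofuran delivers C1 with a two-carbon enol-ether arm and C2 as an ether oxygen. Turning these into the 2′-methyl alkenyl chain and the C2 ketone costs several redox and olefination steps through an epimerisable C1.
- Step economy: faster to the bicycle, slower after it; overall no shorter than the chosen plan.

Alternative 2: The cut removes C6: a cis-hydrindanone from a Pauson–Khand reaction is enlarged by insertion of one carbon between C5 and the C7 carbonyl (Me3SiCHN2, BF3·OEt2) to give A2.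
- In favour: the bicyclic core is made quickly.
- Better than the chosen plan: ring A arrives with C1 (as CH2OPMB), C2 (as a silyl ether) and C3=C4 already set, so the enolate alkenylation of step 12 and its C1 question are avoided.
- Against: the migrating carbon in the insertion (C5 methylene against C8 methine) is not securely controlled, and a cationic 1,2-shift is less predictable than a 6-exo radical closure.
- Against: the C6 methyl is still missing, so C6 and C7 must be set late by substrate control (methylation, then reduction). The chosen plan fixes them in step 1.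
- Against: the C1 arm must pass through an epimerisable α-branched aldehyde.
- Step economy: similar at best.

Alternative 3: The cut is C1–C2: Me2AlCl promotes an intramolecular carbonyl-ene reaction of a C2 enal with a C1=C1′ alkene, closing ring A and giving A3.
- Better than the chosen plan: C1 is set in a ring-forming pericyclic step with its alkenyl group already attached, under kinetic control by a cyclic transition state, and not by an enolate coupling followed by equilibration.
- Equal: after oxidation of the C2 alcohol, the end game (alkyne addition, rearrangement) would match steps 13 and 15.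
- Against: ring B with its three substituents and two cis side arms must be built first without a bicyclic template, which is the hard part of the molecule.
- Against: a Z enal is needed, and Prins or hetero-Diels–Alder paths compete.
- Against: the 2-methylprop-1-enyl group must later be oxidised at one methyl in the presence of the C3 methyl alkene.
- Step economy: longer than the chosen plan.

Key step: step 8

Remarks on the chemistry:
- 15 and 16 are written with the C3 configuration expected from kinetic methylation (methyl trans to the C4a chain). The other C3 epimer would serve equally, because C3 becomes sp2 in 17.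
- The C2 carbinol configuration of 26, 27 and 29 is left open; both epimers converge on 30.
- C1 of 24 is taken as the epimer with the alkenyl group anti to C8, for the reasons in step 12.

## Steps

Step 1
Reactants: 1 (R)-4-benzyl-3-propanoyloxazolidin-2-one; 2 acrolein
Product: 4 (R)-4-benzyl-3-[(2R,3S)-3-hydroxy-2-methylpent-4-enoyl]oxazolidin-2-one, via Z dibutylboron enolate 3 (not isolated)
Conditions: Bu2BOTf, Et3N, CH2Cl2, −78 to 0 °C; 2, −78 °C; pH 7 buffer, MeOH, H2O2, 0 °C
Reagents that add atoms: none
Why: Evans syn-aldol reaction: the Z boron enolate adds through a closed chair transition state on the enolate face left open by the benzyl group. This sets C6 (methyl) and C7 (oxygen) syn in the open chain, which is trans on the future ring B.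

Step 2
Reactants: 4 (R)-4-benzyl-3-[(2R,3S)-3-hydroxy-2-methylpent-4-enoyl]oxazolidin-2-one
Product: 5 (R)-4-benzyl-3-[(2R,3S)-3-(tert-butyldimethylsilyloxy)-2-methylpent-4-enoyl]oxazolidin-2-one
Conditions: TBSOTf, 2,6-lutidine, CH2Cl2, −78 to 0 °C
Reagents that add atoms: tert-butyldimethylsilyl triflate, CC(C)(C)[Si](C)(C)OS(=O)(=O)C(F)(F)F
Why: Silyl triflate silylation of the hindered secondary aldol hydroxyl; the base is too weak for retro-aldol cleavage or epimerisation.

Step 3
Reactants: 5 (R)-4-benzyl-3-[(2R,3S)-3-(tert-butyldimethylsilyloxy)-2-methylpent-4-enoyl]oxazolidin-2-one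
Product: 6 (2S,3S)-3-(tert-butyldimethylsilyloxy)-2-methylpent-4-en-1-ol
Conditions: LiBH4, MeOH (1 equiv), THF, 0 °C
Reagents that add atoms: none
Why: Reductive removal of the auxiliary: hydride attacks the exocyclic imide carbonyl and gives the primary alcohol that becomes C5; the α-stereocentre is not enolised.

Step 4
Reactants: 6 (2S,3S)-3-(tert-butyldimethylsilyloxy)-2-methylpent-4-en-1-ol
Product: 7 tert-butyl{[(3S,4R)-5-iodo-4-methylpent-1-en-3-yl]oxy}dimethylsilane
Conditions: I2, PPh3, imidazole, CH2Cl2, 0 °C to rt
Reagents that add atoms: iodine, II
Why: Appel-type iodination: the primary oxyphosphonium group is displaced by iodide in an SN2 reaction; no stereocentre is involved (the descriptor at the methyl carbon changes only through priorities).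

Step 5
Reactants: 7 tert-butyl{[(3S,4R)-5-iodo-4-methylpent-1-en-3-yl]oxy}dimethylsilane; 8 acetaldehyde N,N-dimethylhydrazone
Product: 10 (4S,5S)-5-(tert-butyldimethylsilyloxy)-4-methylhept-6-enal, via alkylated dimethylhydrazone 9 (not isolated)
Conditions: 8, LiN(i-Pr)2, THF, 0 °C; 7, −78 °C to rt; then aq. oxalic acid, Et2O, rt
Reagents that add atoms: water, O
Why: Alkylation of a lithiated hydrazone (aza-enolate) by the primary iodide, then hydrolysis, is a two-carbon aldehyde homologation that forms C4a–C5; the soft aza-enolate favours substitution over elimination.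

Step 6
Reactants: 10 (4S,5S)-5-(tert-butyldimethylsilyloxy)-4-methylhept-6-enal; 11 methyl vinyl ketone
Product: 13 (S)-4-[(2S,3S)-3-(tert-butyldimethylsilyloxy)-2-methylpent-4-enyl]cyclohex-2-en-1-one, via keto aldehyde 12 (not isolated)
Conditions: (S)-2-(methoxydiphenylmethyl)pyrrolidine (10 mol %), ethyl 3,4-dihydroxybenzoate (20 mol %), neat, 4 °C; then LiOH, i-PrOH, rt
Reagents that add atoms: none
Why: Enamine-catalysed Michael addition followed by intramolecular aldol condensation (Robinson-type annulation). The bulky group of the (S)-catalyst shields one face of the E enamine, so C4a is set under catalyst control, with C6 and C7 too remote to interfere.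

Step 7
Reactants: 13 (S)-4-[(2S,3S)-3-(tert-butyldimethylsilyloxy)-2-methylpent-4-enyl]cyclohex-2-en-1-one
Product: 15 (4R,6R)-4-[(2S,3S)-3-(tert-butyldimethylsilyloxy)-2-methylpent-4-enyl]-6-methylcyclohex-2-en-1-one, via lithium dienolate 14 (not isolated)
Conditions: LiN(i-Pr)2, THF, −78 °C; MeI, −78 to −40 °C
Reagents that add atoms: iodomethane, CI
Why: Kinetic α′-deprotonation gives the cross-conjugated enolate, which is methylated at C3. The trans product is expected, but the C3 configuration has no consequence because C3 becomes sp2 in step 9.

Step 8
Reactants: 15 (4R,6R)-4-[(2S,3S)-3-(tert-butyldimethylsilyloxy)-2-methylpent-4-enyl]-6-methylcyclohex-2-en-1-one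
Product: 16 cis-fused 7-(tert-butyldimethylsilyloxy)-3,6,8-trimethyloctahydronaphthalen-2(1H)-one (ring B and fusion centres as in 37; C3 inherited from 15)
Conditions: Fe(acac)3 (0.5 equiv), PhSiH3 (2.5 equiv), EtOH/(CH2OH)2 5:1, 0.02 M, 60 °C
Reagents that add atoms: none
Why: Fe(acac)3 and PhSiH3 in ethanol form an iron hydride that transfers a hydrogen atom to the terminal CH2 of the vinyl group, giving the secondary C8 radical and the future C8 methyl; the closest known reaction is the metal-hydride HAT reductive olefin–enone coupling, used here in its intramolecular form. The radical adds to the enone β-carbon C8a in a 6-exo-trig closure of ring B, and the α-keto radical at C1 is reduced by divalent iron to the enolate and protonated by the solvent, which returns trivalent iron. C8a is controlled by the tether: in the chair transition state with C6-methyl and C7-OSi equatorial, the C4a–C4 bond is forced axial on the forming ring, so only the cis fusion is reachable, and the new bond is axial on ring A as stereoelectronics require. C8 is controlled by the same chair: the methyl on the radical carbon stays equatorial, trans to the C8a–C1 bond, because the axial position would collide with the axial C4 methylene. The step needs hydrogen-atom transfer to the vinyl group and not to the enone; the preference of the metal hydride for the unhindered, electron-richer terminal alkene secures this. Dilution favours cyclisation over reduction of the C8 radical; a 1,5-hydrogen shift from the allylic C4a–H is the other competing path.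

Step 9
Reactants: 16 cis-fused 7-(tert-butyldimethylsilyloxy)-3,6,8-trimethyloctahydronaphthalen-2(1H)-one
Product: 18 cis-fused 7-(tert-butyldimethylsilyloxy)-3,6,8-trimethyl-4a,5,6,7,8,8a-hexahydronaphthalen-2(1H)-one, via trimethylsilyl enol ether 17 (not isolated)
Conditions: TMSCl, NaI, Et3N, MeCN, rt; then Pd(OAc)2 (1.05 equiv), MeCN, rt
Reagents that add atoms: none
Why: Saegusa–Ito oxidation: equilibrating silylation gives the more substituted C2=C3 enol ether, and the palladium enolate then loses a C4 hydride to give the C3=C4 enone. C3 ceases to be a stereocentre and ring B is untouched.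

Step 10
Reactants: 19 methacrolein
Product: 21 (E)-3-bromo-2-methylprop-2-enal, via 2,3-dibromo-2-methylpropanal 20 (not isolated)
Conditions: Br2, CH2Cl2, −78 to 0 °C; Et3N, 0 °C to rt
Reagents that add atoms: bromine, BrBr
Why: Bromine addition and base-induced loss of HBr from the dibromo aldehyde; the E isomer, with bromine anti to the formyl group, is the thermodynamically preferred one.

Step 11
Reactants: 21 (E)-3-bromo-2-methylprop-2-enal
Product: 22 (E)-1-bromo-3,3-dimethoxy-2-methylprop-1-ene
Conditions: HC(OMe)3, MeOH, p-TsOH (cat.), rt
Reagents that add atoms: trimethyl orthoformate, COC(OC)OC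
Why: Acid-catalysed acetalisation masks the aldehyde against the enolate of step 12 and the acetylide of step 13; the alkene geometry is not affected.

Step 12
Reactants: 18 cis-fused 7-(tert-butyldimethylsilyloxy)-3,6,8-trimethyl-4a,5,6,7,8,8a-hexahydronaphthalen-2(1H)-one; 22 (E)-1-bromo-3,3-dimethoxy-2-methylprop-1-ene
Product: 24 enone 18 carrying at C1 the (E)-3,3-dimethoxy-2-methylprop-1-enyl group (alkenyl anti to C8 as in 37), via lithium enolate 23 (not isolated)
Conditions: LiN(SiMe3)2 (2.2 equiv), THF, −78 °C; 22, Pd2(dba)3 (2.5 mol %), P(t-Bu)3·HBF4 (10 mol %), THF, rt to 40 °C; aq. NH4Cl, −78 °C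
Reagents that add atoms: none
Why: Palladium-catalysed α-alkenylation of a ketone enolate: the kinetic cross-conjugated enolate couples with the alkenyl bromide with retention of the E geometry. C1 is set on the face away from the axial C8a–C8 bond. This epimer (alkenyl pseudo-axial on ring A, anti to C8) is also the more stable one, because the equatorial position runs into the C8 methyl, so reprotonation of the product enolate or a brief mild-base equilibration converges on it.

Step 13
Reactants: 24 enone 18 carrying at C1 the (E)-3,3-dimethoxy-2-methylprop-1-enyl group; 25 tert-butyldimethyl(prop-2-ynyloxy)silane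
Product: 27 C2 tertiary carbinol bearing the 3-(tert-butyldimethylsilyloxy)prop-1-ynyl group at C2 and the (E)-2-methyl-3-oxoprop-1-enyl group at C1, via acetal carbinol 26 (not isolated)
Conditions: 25, n-BuLi, THF, −78 °C; CeCl3, −78 °C; 24, −78 °C; aq. NH4Cl; then PPTS, acetone/H2O, rt
Reagents that add atoms: water, O
Why: Organocerium addition: the weakly basic, oxophilic cerium acetylide adds 1,2 to the hindered, easily enolised C2 ketone without removing the C1 proton. The new C2 centre is lost in step 15, so its configuration is immaterial; mild acid then hydrolyses the allylic acetal to the enal.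

Step 14
Reactants: 27 C2 tertiary carbinol with the (E)-2-methyl-3-oxoprop-1-enyl group at C1; 28 ethyltriphenylphosphonium iodide
Product: 29 C2 tertiary carbinol with the (1E,3Z)-4-iodo-2-methylpenta-1,3-dienyl group at C1
Conditions: 28 (3 equiv), n-BuLi, THF, rt; I2, −78 °C; NaN(SiMe3)2, −78 to −20 °C; 27, −78 °C
Reagents that add atoms: iodine, II
Why: Stork–Zhao-type Wittig reaction: the α-iodo ylide adds to the aldehyde under kinetic control to give the Z iodoalkene (iodine cis to the chain), which stores the later 4Z geometry. Excess ylide absorbs the hydroxyl proton, and at this stage C1–H is not yet flanked by the dienone.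

Step 15
Reactants: 29 C2 tertiary carbinol with the (1E,3Z)-4-iodo-2-methylpenta-1,3-dienyl group at C1
Product: 30 dienone with the (E)-3-(tert-butyldimethylsilyloxy)-2-oxopropylidene group at C2 and the (1E,3Z)-4-iodo-2-methylpenta-1,3-dienyl group at C1
Conditions: MoO2(acac)2 (5 mol %), AuCl(PPh3) (5 mol %), AgOTf (5 mol %), toluene, rt
Reagents that add atoms: none
Why: Meyer–Schuster rearrangement: the molybdenum oxo centre transposes the tertiary hydroxyl to the alkyne carbon activated by the gold cation, and the allenol tautomerises to the enone. The E isomer (acyl on the C1 side) is the thermodynamic one, because the other isomer would press the acyl group against the in-plane C3 methyl, while the pseudo-axial C1 chain relieves allylic strain.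

Step 16
Reactants: 31 propiolic acid; 32 tributyltin hydride
Product: 34 tributylstannyl (E)-3-(tributylstannyl)prop-2-enoate, via tributylstannyl propiolate 33 (not isolated)
Conditions: 32 (2.1 equiv), AIBN (cat.), neat, 70 °C
Reagents that add atoms: none
Why: The acid is first stannylated on oxygen with loss of hydrogen; radical hydrostannation of the alkyne then gives the β-stannyl acrylate, which equilibrates to the E isomer under the radical conditions.

Step 17
Reactants: 30 dienone with the (1E,3Z)-4-iodo-2-methylpenta-1,3-dienyl group at C1; 34 tributylstannyl (E)-3-(tributylstannyl)prop-2-enoate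
Product: 36 bis(tert-butyldimethylsilyl) ether of 37 (C7–O and ketol O silylated; free acid), via tributylstannyl ester 35 (not isolated)
Conditions: Pd2(dba)3 (5 mol %), AsPh3 (40 mol %), CuI (20 mol %), NMP, rt; aq. KF, then 0.1 M HCl
Reagents that add atoms: none
Why: Stille coupling with retention at both partners joins C4′ to C5′ under neutral conditions, so the Z C3′=C4′ bond and the base-sensitive C1–H are left alone. CuI and AsPh3 speed up transmetalation at the hindered α-methyl alkenyl iodide, and the stannyl ester is cleaved on work-up.

Step 18
Reactants: 36 bis(tert-butyldimethylsilyl) ether of 37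
Product: 37 (2E,4Z,6E)-7-[(1R,2E,4aS,6S,7R,8R,8aR)-7-hydroxy-2-(3-hydroxy-2-oxopropylidene)-3,6,8-trimethyl-1,2,4a,5,6,7,8,8a-octahydronaphthalen-1-yl]-4,6-dimethylhepta-2,4,6-trienoic acid
Conditions: HF·pyridine, pyridine, THF, 0 °C to rt
Reagents that add atoms: none
Why: Buffered fluoride desilylation removes both silyl ethers without base, which the doubly allylic C1–H and the Z trienoic acid would not tolerate.

## Compound list

1 | (R)-4-benzyl-3-propanoyloxazolidin-2-one | CCC(=O)N1C(=O)OC[C@H]1Cc1ccccc1 | starting material
2 | acrolein | C=CC=O | starting material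
3 | (R)-4-benzyl-3-[(Z)-1-(dibutylboryloxy)prop-1-enyl]oxazolidin-2-one | C/C=C(\OB(CCCC)CCCC)N1C(=O)OC[C@H]1Cc1ccccc1 | intermediate
4 | (R)-4-benzyl-3-[(2R,3S)-3-hydroxy-2-methylpent-4-enoyl]oxazolidin-2-one | O=C1OC[C@@H](Cc2ccccc2)N1C(=O)[C@H](C)[C@@H](O)C=C | intermediate
5 | (R)-4-benzyl-3-[(2R,3S)-3-(tert-butyldimethylsilyloxy)-2-methylpent-4-enoyl]oxazolidin-2-one | O=C1OC[C@@H](Cc2ccccc2)N1C(=O)[C@H](C)[C@@H](O[Si](C)(C)C(C)(C)C)C=C | intermediate
6 | (2S,3S)-3-(tert-butyldimethylsilyloxy)-2-methylpent-4-en-1-ol | OC[C@H](C)[C@@H](O[Si](C)(C)C(C)(C)C)C=C | intermediate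
7 | tert-butyl{[(3S,4R)-5-iodo-4-methylpent-1-en-3-yl]oxy}dimethylsilane | IC[C@H](C)[C@@H](O[Si](C)(C)C(C)(C)C)C=C | intermediate
8 | acetaldehyde N,N-dimethylhydrazone | C/C=N/N(C)C | starting material
9 | N,N-dimethylhydrazone of 10 | CN(C)/N=C/CC[C@H](C)[C@@H](O[Si](C)(C)C(C)(C)C)C=C | intermediate
10 | (4S,5S)-5-(tert-butyldimethylsilyloxy)-4-methylhept-6-enal | O=CCC[C@H](C)[C@@H](O[Si](C)(C)C(C)(C)C)C=C | intermediate
11 | methyl vinyl ketone | CC(=O)C=C | starting material
12 | (S)-2-[(2S,3S)-3-(tert-butyldimethylsilyloxy)-2-methylpent-4-enyl]-5-oxohexanal | CC(=O)CC[C@@H](C[C@H](C)[C@@H](O[Si](C)(C)C(C)(C)C)C=C)C=O | intermediate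
13 | (S)-4-[(2S,3S)-3-(tert-butyldimethylsilyloxy)-2-methylpent-4-enyl]cyclohex-2-en-1-one | O=C1CC[C@@H](C[C@H](C)[C@@H](O[Si](C)(C)C(C)(C)C)C=C)C=C1 | intermediate
14 | lithium dienolate of 13 (cross-conjugated, C2–O/C3) | [Li+].[O-]C1=CC[C@@H](C[C@H](C)[C@@H](O[Si](C)(C)C(C)(C)C)C=C)C=C1 | intermediate
15 | (4R,6R)-4-[(2S,3S)-3-(tert-butyldimethylsilyloxy)-2-methylpent-4-enyl]-6-methylcyclohex-2-en-1-one | C[C@@H]1C[C@@H](C[C@H](C)[C@@H](O[Si](C)(C)C(C)(C)C)C=C)C=CC1=O | intermediate
16 | cis-fused 7-(tert-butyldimethylsilyloxy)-3,6,8-trimethyloctahydronaphthalen-2(1H)-one; 6-Me, 7-OSi, 8-Me all equatorial; 8-Me trans to C8a–C1 | C[C@@H]1C[C@H]2C[C@H](C)[C@@H](O[Si](C)(C)C(C)(C)C)[C@H](C)[C@H]2CC1=O | intermediate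
17 | C2=C3 trimethylsilyl enol ether of 16 | CC=1C[C@H]2C[C@H](C)[C@@H](O[Si](C)(C)C(C)(C)C)[C@H](C)[C@H]2CC=1O[Si](C)(C)C | intermediate
18 | cis-fused 7-(tert-butyldimethylsilyloxy)-3,6,8-trimethyl-4a,5,6,7,8,8a-hexahydronaphthalen-2(1H)-one (C3=C4 enone) | CC1=C[C@H]2C[C@H](C)[C@@H](O[Si](C)(C)C(C)(C)C)[C@H](C)[C@H]2CC1=O | intermediate
19 | methacrolein | CC(=C)C=O | starting material
20 | 2,3-dibromo-2-methylpropanal | CC(Br)(CBr)C=O | intermediate
21 | (E)-3-bromo-2-methylprop-2-enal | Br/C=C(C)/C=O | intermediate
22 | (E)-1-bromo-3,3-dimethoxy-2-methylprop-1-ene | Br/C=C(C)/C(OC)OC | intermediate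
23 | lithium enolate of 18 (C1=C2–O) | CC1=C[C@H]2C[C@H](C)[C@@H](O[Si](C)(C)C(C)(C)C)[C@H](C)[C@H]2C=C1[O-].[Li+] | intermediate
24 | 18 with the (E)-3,3-dimethoxy-2-methylprop-1-enyl group at C1, anti to C8 | CC1=C[C@H]2C[C@H](C)[C@@H](O[Si](C)(C)C(C)(C)C)[C@H](C)[C@H]2[C@H](/C=C(C)/C(OC)OC)C1=O | intermediate
25 | tert-butyldimethyl(prop-2-ynyloxy)silane | C#CCO[Si](C)(C)C(C)(C)C | starting material
26 | C2 carbinol from 24 and 25, acetal intact (C2 configuration open) | CC1=C[C@H]2C[C@H](C)[C@@H](O[Si](C)(C)C(C)(C)C)[C@H](C)[C@H]2[C@H](/C=C(C)/C(OC)OC)C1(O)C#CCO[Si](C)(C)C(C)(C)C | intermediate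
27 | C2 carbinol with the (E)-2-methyl-3-oxoprop-1-enyl group at C1 (C2 configuration open) | CC1=C[C@H]2C[C@H](C)[C@@H](O[Si](C)(C)C(C)(C)C)[C@H](C)[C@H]2[C@H](/C=C(C)/C=O)C1(O)C#CCO[Si](C)(C)C(C)(C)C | intermediate
28 | ethyltriphenylphosphonium iodide | CC[P+](c1ccccc1)(c1ccccc1)c1ccccc1.[I-] | starting material
29 | C2 carbinol with the (1E,3Z)-4-iodo-2-methylpenta-1,3-dienyl group at C1 (C2 configuration open) | CC1=C[C@H]2C[C@H](C)[C@@H](O[Si](C)(C)C(C)(C)C)[C@H](C)[C@H]2[C@H](/C=C(C)/C=C(C)\I)C1(O)C#CCO[Si](C)(C)C(C)(C)C | intermediate
30 | dienone: C2 (E)-3-(tert-butyldimethylsilyloxy)-2-oxopropylidene; C1 (1E,3Z)-4-iodo-2-methylpenta-1,3-dienyl; C7 silyl ether | CC1=C[C@H]2C[C@H](C)[C@@H](O[Si](C)(C)C(C)(C)C)[C@H](C)[C@H]2[C@H](/C=C(C)/C=C(C)\I)/C1=C\C(=O)CO[Si](C)(C)C(C)(C)C | intermediate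
31 | propiolic acid | C#CC(=O)O | starting material
32 | tributyltin hydride | CCCC[SnH](CCCC)CCCC | starting material
33 | tributylstannyl propiolate | C#CC(=O)O[Sn](CCCC)(CCCC)CCCC | intermediate
34 | tributylstannyl (E)-3-(tributylstannyl)prop-2-enoate | CCCC[Sn](CCCC)(CCCC)/C=C/C(=O)O[Sn](CCCC)(CCCC)CCCC | intermediate
35 | tributylstannyl ester of 36 | CC1=C[C@H]2C[C@H](C)[C@@H](O[Si](C)(C)C(C)(C)C)[C@H](C)[C@H]2[C@H](/C=C(C)/C=C(C)\C=C\C(=O)O[Sn](CCCC)(CCCC)CCCC)/C1=C\C(=O)CO[Si](C)(C)C(C)(C)C | intermediate
36 | bis(tert-butyldimethylsilyl) ether of 37 (free acid) | CC1=C[C@H]2C[C@H](C)[C@@H](O[Si](C)(C)C(C)(C)C)[C@H](C)[C@H]2[C@H](/C=C(C)/C=C(C)\C=C\C(=O)O)/C1=C\C(=O)CO[Si](C)(C)C(C)(C)C | intermediate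
37 | (2E,4Z,6E)-7-[(1R,2E,4aS,6S,7R,8R,8aR)-7-hydroxy-2-(3-hydroxy-2-oxopropylidene)-3,6,8-trimethyl-1,2,4a,5,6,7,8,8a-octahydronaphthalen-1-yl]-4,6-dimethylhepta-2,4,6-trienoic acid | CC1=C[C@H]2C[C@H](C)[C@@H](O)[C@H](C)[C@H]2[C@H](/C=C(C)/C=C(C)\C=C\C(=O)O)/C1=C\C(=O)CO | target

## Step count and risks

Total step count: 18. Longest linear sequence: 15 steps (steps 1 to 9, 12 to 15, 17 and 18). Steps 10 and 11 make 22, and step 16 makes 34.

Least certain steps:

Step 8 (key step). The C8 radical may be reduced before it cyclises (net hydrogenation of the vinyl group), or it may take the allylic C4a hydrogen by a 1,5-shift. A boat-like closure would also erode control at C8, which cannot be corrected afterwards. Fallback, setting out from 15 and returning at 16: a thiyl-radical chain replaces the metal hydride. Thiophenol (slow addition) and AIBN in benzene at 80 °C add PhS• to the terminal vinyl carbon; the C8 radical closes 6-exo onto C8a and the α-keto radical takes hydrogen from the thiol, giving the 8-(phenylthiomethyl) decalone F1. Raney Ni in ethanol/acetone then cleaves the C–S bond to leave the C8 methyl of 16. The larger group on the radical carbon should reinforce the equatorial preference.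

Step 12. Proton exchange between product and enolate can move the enolate to the γ-position (C4a), shift the new alkene into conjugation with C2=O, or leave C1 as the kinetic protonation epimer. Fallback, setting out from 18 and returning at 24: polarity inversion at C1. Enolate 23 is quenched with N-bromosuccinimide to the C1 bromo enone F2. 22 is converted into its alkenylzinc chloride (t-BuLi, then ZnCl2). A nickel-catalysed Negishi-type coupling of the secondary α-bromo ketone (NiCl2·glyme, bipyridine-type ligand, THF/DMA, 0 °C) then forms C1–C1′ through a C1 radical captured on the open face, with no enolate present after the bond is made.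

Step 14. The basic ylide may deprotonate the enal γ-position (C1–H) or stall on the alkoxide instead of adding to the carbonyl, and Z selectivity may erode. Fallback, setting out from 27 and returning at 36:
- Ramirez olefination (CBr4, PPh3, Et3N, CH2Cl2, 0 °C) gives the 1,1-dibromodiene F3.
- Palladium-catalysed Negishi coupling with Me2Zn [PdCl2(DPEphos), THF] replaces selectively the bromine trans to the chain and leaves the Z bromide F4, which has the geometry of 29.
- Meyer–Schuster rearrangement as in step 15 gives the bromo dienone F5.
- Stille coupling with 34 under conditions suited to alkenyl bromides [Pd(P(t-Bu)3)2, CsF, NMP] rejoins the route at 36.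

Step 15. Ionisation of the tertiary carbinol, which is both allylic and propargylic, can divert the rearrangement toward transposition of oxygen to C4, dehydration toward C1, or gold-induced cyclisation of the vinyl-allene intermediate. Fallback, setting out from 29 and returning at 30: formal hydration, then dehydration. Hydroxyl-directed trans-hydrosilylation with (EtO)3SiH and [Cp*Ru(MeCN)3]PF6 places silicon on the alkyne carbon remote from C2 (vinylsilane F6). Tamao–Fleming oxidation (KF, KHCO3, H2O2) gives the β-hydroxy ketone F7. Dehydration of this tertiary aldol with Burgess reagent gives 30 without exposing the carbinol to a Lewis acid.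

Further compounds
F1 | step 8 | cis-fused 7-(tert-butyldimethylsilyloxy)-3,6-dimethyl-8-(phenylthiomethyl)octahydronaphthalen-2(1H)-one | C[C@@H]1C[C@H]2C[C@H](C)[C@@H](O[Si](C)(C)C(C)(C)C)[C@H](CSc3ccccc3)[C@H]2CC1=O
F2 | step 12 | 1-bromo derivative of 18 (C1 configuration open) | CC1=C[C@H]2C[C@H](C)[C@@H](O[Si](C)(C)C(C)(C)C)[C@H](C)[C@H]2C(Br)C1=O
F3 | step 14 | C2 carbinol with the (E)-4,4-dibromo-2-methylbuta-1,3-dienyl group at C1 | CC1=C[C@H]2C[C@H](C)[C@@H](O[Si](C)(C)C(C)(C)C)[C@H](C)[C@H]2[C@H](/C=C(C)/C=C(Br)Br)C1(O)C#CCO[Si](C)(C)C(C)(C)C
F4 | step 14 | C2 carbinol with the (1E,3Z)-4-bromo-2-methylpenta-1,3-dienyl group at C1 | CC1=C[C@H]2C[C@H](C)[C@@H](O[Si](C)(C)C(C)(C)C)[C@H](C)[C@H]2[C@H](/C=C(C)/C=C(C)\Br)C1(O)C#CCO[Si](C)(C)C(C)(C)C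
F5 | step 14 | bromo analogue of 30 | CC1=C[C@H]2C[C@H](C)[C@@H](O[Si](C)(C)C(C)(C)C)[C@H](C)[C@H]2[C@H](/C=C(C)/C=C(C)\Br)/C1=C\C(=O)CO[Si](C)(C)C(C)(C)C
F6 | step 15 | triethoxysilyl alkene from trans-hydrosilylation of 29 (silicon remote from C2) | CC1=C[C@H]2C[C@H](C)[C@@H](O[Si](C)(C)C(C)(C)C)[C@H](C)[C@H]2[C@H](/C=C(C)/C=C(C)\I)C1(O)/C=C(\[Si](OCC)(OCC)OCC)CO[Si](C)(C)C(C)(C)C
F7 | step 15 | β-hydroxy ketone (C2 carbinol with a 3-(tert-butyldimethylsilyloxy)-2-oxopropyl group) | CC1=C[C@H]2C[C@H](C)[C@@H](O[Si](C)(C)C(C)(C)C)[C@H](C)[C@H]2[C@H](/C=C(C)/C=C(C)\I)C1(O)CC(=O)CO[Si](C)(C)C(C)(C)C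
A1 | alternative 1 | cis-fused C7 ketone with C6 and C8 methyl groups and a dihydrofuran fused across C1–C2 | CC1=C[C@H]2C[C@H](C)C(=O)[C@H](C)[C@H]2[C@@H]3C=CO[C@H]13
A2 | alternative 2 | cis-decalin C7 ketone without the C6 methyl, with CH2OPMB on C1 and a silyl ether on C2 | CC1=C[C@H]2CCC(=O)[C@H](C)[C@H]2[C@H](COCc3ccc(OC)cc3)[C@H]1O[Si](C)(C)C(C)(C)C
A3 | alternative 3 | cis-decalin C2 allylic alcohol with a 2-methylprop-1-enyl group on C1 and the C7 silyl ether | CC1=C[C@H]2C[C@H](C)[C@@H](O[Si](C)(C)C(C)(C)C)[C@H](C)[C@H]2[C@H](C=C(C)C)[C@H]1O
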